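Subtraction is the easy step: in the epsilon run, whatever starting material and target leave short of the charge is self-condensation product.

the same everywhere: starting material 0.50 M
- epsilon: reagent 1 equiv (fed, over 10 min); the very flask that is asked about, followed so far; the fed solution adds 0.10 times the starting volume
- flask: reagent 1.00 equiv (fed, over 10 min); the fed solution adds 0.10 times the starting volume; time 30 min
epsilon run (percent of the starting material charged)

| time / min | target / % | starting material / % |
|---|---|---|
| 0.833 | 0.1 | 89.5 |
| 2.00 | 1.1 | 77.8 |
| 4.00 | 2.7 | 61.9 |
| 6.00 | 6.4 | 51.2 |

(readings scatter by 0.3 percentage points)
- in percentages every species weighs as the starting material in it: one self-condensation product counts as two
- charges are per starting volume, the dose included; the dosed solution carries all of it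
- reactions considered so far: starting material + reagent <-> target; 2 starting material -> self-condensation product
- the reaction counts as stopped when no species that holds the starting material changes by six tenths of a point or more over the second half of the time
* at 30 min, what has stopped the reaction, if anything has (forward and back rates have come level / all of the starting material has reacted / the reagent has run out first / it is still moving)
* the target standing at 30 min, as a percentage of the starting material charged

Between 2.00 min and 6.00 min, the shortfall in the epsilon run grows by 4.02 times the gain in target, and I call that ratio the split. Call A the free starting material and B the free reagent (fed minus target), both in points of the starting-material charge. The forward rates then stand as A squared to A times B, so the split goes as A/B and dilution cancels. At 4.00 min that reads 2.42 for S, the selectivity factor: the split times B over A.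

At 6.00 min, S gives a split of 2.31. If the remaining 51.2% of starting material divides that way, my own reckoning puts the target near 21.9%.

The forecast says it is still moving and 27% (22% to 31%), from “Stepping forward by hand”, which is higher than my figure.

The answer for the flask is again "it is still moving", with 20.9% target, so the forecast is right on the first and 6.1 percentage points too high on the second.

    starting material + reagent ⇌ target (K = 4.20 /M, k = 0.00210 /M/s)
    2 starting material → self-condensation product (k = 0.00230 /M/s)

In the flask asked about, self-condensation uses starting material at 4.3 times the forward target step at 3.61 min and 0.40 times at 30.0 min, where S with the standing 14.6% starting material and 79.1% reagent gives a split of 0.447. In the neighbour flask with 0.600 equiv of reagent, S with 16.7% starting material and 77.2% of its own reagent charge gives a split of 0.875 at 30.0 min, higher than in the flask asked about, and its target stands at 13.7%.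

The readings are calculated for substances that don't exist.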